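The data were computed for an exercise; scatter was added.

Early on, the two runs show how fast dissolved electrophile becomes product, and from that I want one number: the constant λ with which electrophile disappears by either way out. With the solid gone, the reacted part c is what is left after subtracting the remaining electrophile, because product and dormant form both count as reacted.

| setting | oak | elm | flask |
|---|---|---|---|
| solid electrophile | 0.80 M | 0.80 M | 0.80 M |
| nucleophile | 0.96 M | 0.96 M | 0.960 M |
| free base | 0.96 M | 0.64 M | 0.960 M |
| remark | the very flask that is asked about, followed so far | run made earlier |  |
| time |  |  | 30 h |

| run | time / h | solid electrophile / % | product / % |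
|---|---|---|---|
| oak | 1.33 | 81.2 | 1.4 |
| oak | 2.50 | 68.2 | 2.5 |
| oak | 4.00 | 56.4 | 5.2 |
| oak | 8.00 | 31.6 | 15.1 |
| oak | 15.0 | 0.1 | 31.8 |
| elm | 2.00 | 73.4 | 1.7 |
| elm | 5.00 | 49.4 | 8.5 |
| elm | 10.0 | 22.4 | 19.8 |
| elm | 15.0 | 0 | 30.2 |
| elm | 20.0 | 0 | 37.9 |

(each reading ± 0.5 percentage points)

- part of the solid electrophile that has reacted (what has only dissolved counts as not reacted) at 30 h
- share of the unused nucleophile that is free and not bound as protonated nucleophile, at 30 h

- given per volume of solution although it is solid: solid electrophile
- the numbers in the tables scatter by 0.5 percentage points (one standard deviation)
- steps under discussion: acid set free + free base <-> salt of the base; nucleophile + acid set free <-> protonated nucleophile; electrophile <-> dormant form; solid electrophile <-> electrophile; electrophile + nucleophile -> acid set free + product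
- at the start none of the solid electrophile is in solution
- what has only dissolved of solid electrophile counts as not reacted
- what has gone from electrophile into another species counts as reacted, even if it can come back
- the earlier runs do not show how much of nucleophile is bound; that part of a forecast is a guess

1. Let s be product gained per hour over the mean pool, the pool being charge minus solid minus product. Early, s is 0.0510 /h in oak and 0.0677 /h in elm. These readings are small, so I take the mean, 0.0593 /h.

2. From 15.0 h to 20.0 h in elm, s is 0.0234 /h. Used nucleophile does not reach that far by my estimate: with 71.6% left, the early s scaled down to a pseudo-first-order constant k′ is still 0.0425 /h, higher than that late s.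

3. Could bound nucleophile be the cause? Product at 15.0 h is 31.8% in oak and 30.2% in elm, despite 0.96 M against 0.64 M of free base, so I read dormant form. Then I estimate that in that elm window 54.9% of the pool is electrophile, and that dormant per product, a selectivity factor ρ, is 0.873.

4. So λ = k′ + ρk′ = 0.0796 /h, the loss constant of electrophile by both ways together. But λ drifts as nucleophile falls, so I count on this window being central. I let the charge enter at one moment, when oak's solid reads half gone, interpolated at 5.03 h, and the stretch from there to 30 h centres at 17.5 h, as the window does.

5. Electrophile left by this estimate: 13.7%, so I commit to c = 86.3%. For fr, the free share of the unused nucleophile, I have only a guess.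

The forecast gives 57% and 85%, holding that “the slowdown looks more like a dormant reservoir than protonation”. My c stands higher.

The flask gives c = 88.9% and fr = 88.2%.

    acid set free + free base ⇌ salt of the base, settled at all times (K = 8790 /M)
    nucleophile + acid set free ⇌ protonated nucleophile, settled at all times (K = 2700 /M)
    electrophile ⇌ dormant form (K = 23.0, k = 0.0518 /h)
    solid electrophile ⇌ electrophile, rate k4*(cs4 - [electrophile]) while solid is left; crystals form when [electrophile] > cs4 (solubility = 0.460 M, k = 0.306 /h)
    electrophile + nucleophile → acid set free + product (k = 0.0721 /M/h)

At 30.0 h this flask holds 11.1% electrophile, against my 13.7%, with 45.3% product and 43.6% dormant form. The forward rate to product over that to dormant form falls from 1.3 just after the start to 0.73 at the asked time.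

For the neighbour flask with 0.24 M of nucleophile, all else as in this flask, I scale k′ by the charge and keep ρk′, so my λ becomes 0.0477 /h and my c comes to 69.6%. Computed, that neighbour gives 73.6%.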